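## Structural features

The target is a C30 tetracycle made of two bicycles: a trans-fused perhydro-1-benzoxepine (ring A, the oxepan-3-one O20/C21/C11/C13/C14/C15/C17; ring B, the cyclohexane C10/C11/C21/C22/C23/C24) and a cis-fused decalin (ring C, C2 to C7; ring D, C5/C6/C27/C30/C31/C32). The halves meet only through the C9 methylene and the E-trisubstituted exocyclic alkene C7=C8, in which C9 lies cis to C2. Ring B carries four contiguous stereocentres: the tertiary carbinol C24, the C10 methine wedged between two fully substituted carbons, the quaternary C11 and the ether carbon C21. The C24 and C12 methyls are 1,3-diaxial and the C24 hydroxyl is equatorial. The decalin carries C2, C5, C6 and the tertiary carbinol C32, whose methyl points into the concave face of the cis-fused system. Fragile points are the two tertiary alcohols (elimination), the exocyclic alkene (acid-induced migration), and intermediates with a quaternary carbon between two carbonyls (retro-Claisen cleavage). The real difficulty is that both carbinols carry their methyl on the more hindered face, where direct methyl addition to a ketone would not put it, and that C10 is sterically buried. The key step exploits the C24 carbinol (methyl and hydroxyl) bonded to C10, which is bonded to quaternary C11 in ring B: this is what a 1-acetylcyclopentanol next to an angular methyl leaves after a one-carbon ring expansion.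

## Logic of the disconnections

45 ⇒ 44 ⇒ 43. No skeletal bond is cut; the free C24 hydroxyl and the C15 carbonyl are traced back to a silyl ether and a C15 carbinol. The reason is that C15 must not be a ketone while the far more hindered C10 carbonyl is methylenated and while boranes are present. The forward steps must oxidise only the secondary alcohol and then free the tertiary one without disturbing the C7=C8 alkene.

43 ⇒ 23 + 41. The C8–C9 bond is cut. It is the only bond joining the two bicycles, so the cut gives two halves of similar size. The forward step needs hydroboration of 23 with hydrogen delivered to C10 from the face opposite the axial C12 and C25 methyls, and a coupling that keeps the geometry of 41.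

23 ⇒ 21 ⇒ 20. C10=C9 is cut back to the C10 ketone and C15 is returned to its ketone. This leaves a bicyclic diketone with all four ring-B centres in place. The forward steps need a hydride that distinguishes C15 from C10 and a small carbon nucleophile that can reach C10.

20 ⇒ 18 (through 19). The O20–C21 bond is cut, so ring A opens to a hydroxy ketone side chain on ring B. The forward step must form the hemiketal at C21 and not at C10, and hydride must add axially to give the trans fusion.

18 ⇒ 17 ⇒ 15 + 16. C17–O20 is removed (alkene hydration) and C15–C17 is cut. The gem-dimethyl carbinol thus comes from an isopropenyl unit, and C15 is the carbonyl of an enol lactone that keeps C21 masked while the organometallic is present. The forward step needs a single addition of 16.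

15 ⇒ 14 ⇒ 13 ⇒ 12. C15 and C21 are reconnected through one extra carbon (Cx), the reverse of an oxidative enone cleavage, and the silyl group is removed. This turns the side chain into a cyclohexenone and reveals a bicyclic enedione. The forward cleavage must spare the α-oxygenated C10 ketone, hence the silyl ether.

12 ⇒ 11. This is the key disconnection: C23–C24 is cut and C23–C10 re-formed, contracting ring B to a cyclopentane that bears hydroxyl and acetyl on C10. The gain is a hydrindenone with one stereocentre beside the angular methyl. The forward step needs migration of C23 and not of C11, through the syn ketol conformer.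

11 ⇒ 10 ⇒ 9 ⇒ 8 ⇒ 6 + 7. The C24 carbonyl goes back to a carbinol, the two C–O bonds at C10 and C24 to the C10=C24 alkene, and that alkene to the C10 ketone and ylide 7. The enone carbonyl has to be masked without moving its double bond, and osmylation has to occur anti to C12.

6 ⇒ 5 ⇒ 3 ⇒ 1 + 2. After unmasking, Cx=C21 (aldol condensation) and C11–C13 (Michael addition) are cut. The forward aldol must be enantioselective for the R configuration at C11.

41 ⇒ 40 ⇒ 39. C8–I is traced to C8–B and the C7=C8 alkene is cut to the C7 ketone and a one-carbon diboryl carbanion. The forward olefination must place boron cis to C2.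

39 ⇒ 38 ⇒ 37 ⇒ 36 ⇒ 35. The C7 ketone goes back to the C7 carbinol, then C7–O and C2–H to the C7=C2 alkene, the C32–O bond to the C32=C33 alkene, and that to the C32 ketone. All that remains is a cis-fused octalone. Forward, oxygen must reach C32 and hydrogen C2 from the convex face.

35 ⇒ 33 (through 34) ⇒ 32. C31–C32 is cut (intramolecular acylation) and the ester exchanged for the auxiliary imide. Ring D opens to a cis-1,2-disubstituted cyclohexene.

32 ⇒ 31 + 26. C5–C6 and C3–C4 are cut (Diels–Alder). The forward step must be endo (cis C5/C6), bond the substituted diene terminus to the α-carbon, and be face-selective through the auxiliary.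

31 ⇒ 30 ⇒ 28 + 29; 28 ⇒ 27; 26 ⇒ 24 + 25. C6=C7 is cut (phosphonate olefination of a lactol), the C–I bond goes back to C–O, and the N-acyl bond is cut.

## Other disconnections considered

Alternative 1: The cut is C21–C11 and C14–C13 (a cyclobutane), followed by cleavage of C14–C21. Forward, an intramolecular enone–alkene [2+2] photocycloaddition would close ring B and the cyclobutane to give A1, and opening of the strained C14–C21 bond would enlarge the furanone to the oxepan-3-one. In its favour: two C–C bonds, ring B and quaternary C11 arise in one step, and ring A arrives with C15 already a ketone and with the gem-dimethyl group in place. In these respects it is better than the chosen plan, which forms one skeletal bond in its key step and needs an oxidative cleavage plus a C15 redox detour. Against it: C24 and C10 must be set on the open chain before irradiation, so the key step does not solve the hardest carbinol. The facial course at C11/C21 rests on tether conformation in an excited-state, stepwise process, and the fragmentation must still deliver the trans ring fusion. Mechanistically the chosen ground-state suprafacial shift is easier to predict; in step count the two plans are probably comparable once the photosubstrate's two adjacent stereocentres are made; for the left half and the fragment union they are equal.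

Alternative 2: The cut is O20–C17 and C10–C11. Forward, a TMSOTf-triggered bis-epoxide cascade would close the oxepane and ring B together to give A2. In its favour: both rings, C11 and C21 come from an acyclic chain whose stereochemistry derives from asymmetric epoxidation. This is the highest gain in rings and bonds per step of all the plans, so it is better here, and the C9 ester is a more convenient handle than the hindered C10 methylenation of the chosen route. Against it: seven-membered (endo) opening must beat the six-membered (exo) mode. A2 has C24 as a ketone, and methyl addition there is expected to come equatorially and give the C24 epimer. C15 needs a later oxidation, which equals the redox bracket of the chosen plan. The chosen plan is longer for rings A/B but is the only one in which the key step itself sets C24.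

Alternative 3: The cut is C5–C6 with cleavage of C2–O. Forward, a ring-contracting ester-enolate Claisen rearrangement through a boat would give A3. This concerns rings C and D, so it complements rather than replaces the chosen key step. In its favour: the cis C5/C6 relationship and the C2=C7 alkene arise by chirality transfer with no auxiliary to remove. A3 carries the same ring-C pattern as 33, so in what it delivers it is the equal of step 21 and better in atom economy. Against it: it needs an enantioenriched lactone with a fully substituted carbinol centre and a defined E-alkene, probably costing more steps than 31 and 26, and it leaves C24 and ring B untouched. Both routes would still have to close ring D and set C32 and C2 afterwards.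

Key step: step 8

Remarks on the chemistry (assumptions):
- Atom numbers are the positions of the heavy atoms in the target SMILES (C1 to O34); the enone carbon that is later excised is called Cx.
- The SMILES is read as follows: H5 and H6 cis (cis-decalin), the C32 hydroxyl cis to H5, the C2 methyl cis to C27, and C7=C8 E with C9 cis to C2.
- 21, 22, 23, 42 and 43 are carried as mixtures of C15 epimers (22 also at C10); these centres are erased in steps 16 and 31.

Step 1
Reactants: 1 2-methylcyclopentane-1,3-dione; 2 methyl vinyl ketone
Product: 3 2-methyl-2-(3-oxobutyl)cyclopentane-1,3-dione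
Conditions: H2O, AcOH (cat.), 75 °C
Reagents that add atoms: none
Why: Michael addition of the acidic 1,3-dione to the enone forms C11–C13; the new quaternary carbon is not yet stereogenic.

Step 2
Reactants: 3 2-methyl-2-(3-oxobutyl)cyclopentane-1,3-dione
Product: 5 (R)-Hajos–Parrish ketone, via cis-ketol 4 (not isolated)
Conditions: D-proline (3 mol%), DMF, rt; then H2SO4 (cat.), 95 °C
Reagents that add atoms: none
Why: Hajos–Parrish reaction (proline-catalysed desymmetrising aldol, then dehydration); D-proline selects the ring carbonyl that makes C11 R, the mirror image of the well-known L-proline result.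

Step 3
Reactants: 5 (R)-Hajos–Parrish ketone
Product: 6 enone dithiolane of 5
Conditions: HSCH2CH2SH (1.05 equiv), TsOH (cat.), AcOH, rt
Reagents that add atoms: ethane-1,2-dithiol SCCS
Why: Acid-catalysed thioketalisation, which in ene-diones of this type takes the conjugated carbonyl and leaves the neopentyl cyclopentanone free. Unlike an O-acetal or dienol ether it does not shift the double bond to C21=C22, which would make H23 doubly activated and quench the ylide of step 4.

Step 4
Reactants: 6 enone dithiolane of 5; 7 ethyltriphenylphosphonium bromide
Product: 8 (Z)-ethylidene dithiolane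
Conditions: KOtBu, THF, reflux
Reagents that add atoms: none
Why: Wittig olefination of a hindered cyclopentanone as practised on 17-oxo steroids; the Z isomer should dominate, but the geometry does not matter because C24 becomes a carbonyl in step 7.

Step 5
Reactants: 8 (Z)-ethylidene dithiolane
Product: 9 ethylidene enone
Conditions: MeI, CaCO3, MeCN/H2O, 60 °C
Reagents that add atoms: water O
Why: Alkylative hydrolysis of the dithiolane (S-methylation, then solvolysis of the allyl-stabilised thionium ion); MeI leaves the trisubstituted alkene alone and frees the enone before any osmium chemistry.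

Step 6
Reactants: 9 ethylidene enone
Product: 10 diol
Conditions: OsO4 (2 mol%), NMO, acetone/H2O, rt
Reagents that add atoms: N-methylmorpholine N-oxide C[N+]1([O-])CCOCC1; water O
Why: Catalytic syn-dihydroxylation; OsO4 selects the electron-rich ethylidene over the enone and adds to the face remote from the angular C12 methyl, which places the C10 hydroxyl anti to that methyl.

Step 7
Reactants: 10 diol
Product: 11 α-ketol
Conditions: SO3·pyridine, DMSO, Et3N, CH2Cl2, 0 °C
Reagents that add atoms: none
Why: Parikh–Doering oxidation of the secondary alcohol; activated-DMSO conditions do not cleave the vicinal diol and leave the tertiary hydroxyl free.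

Step 8
Reactants: 11 α-ketol
Product: 12 ring-expanded hydroxy diketone
Conditions: BF3·OEt2 (2 equiv), CH2Cl2, −20 to 0 °C
Reagents that add atoms: none
Why: Acyloin (α-ketol) rearrangement: BF3 activates the acetyl oxygen while the C10 hydroxyl is held syn to it, so the C10–C23 bond lies parallel to the π* orbital of C24=O and shifts suprafacially to C24 as C10–O becomes a carbonyl. The closest known reaction is the D-homoannulation of 17α-hydroxy-20-oxo steroids, where BF3 moves the ring methylene and leaves the hydroxyl anti and the methyl syn to the angular methyl. Ring B is not closed by a new cyclisation; it grows from five to six members by this 1,2-shift, driven by relief of cyclopentane strain and exchange of a methyl ketone for a ring ketone. The new stereocentre C24 is controlled by the syn O–C10–C24–O conformer: the acetyl methyl lies on the C12 face and the carbonyl oxygen on the opposite face, and both stay there. The step needs migration of C23 rather than quaternary C11; C11 carries the electron-poor enone carbon C21, which lowers its migratory aptitude. BF3 is chosen over an aluminium alkoxide because alkoxide chelates are reported to favour shift of the more substituted carbon in the steroid series and would expose the vinylogous 1,3-diketone of 12 to retro-Claisen attack. Short exposure at low temperature should prevent a second ketol shift (methyl from C24 to C10).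

Step 9
Reactants: 12 ring-expanded hydroxy diketone
Product: 13 triethylsilyl ether of 12
Conditions: TESOTf, 2,6-lutidine, CH2Cl2, 0 °C
Reagents that add atoms: triethylsilyl triflate CC[Si](CC)(CC)OS(=O)(=O)C(F)(F)F
Why: Silylation of a tertiary alcohol with a silyl triflate; the ether stops periodate cleavage of the α-ketol in step 10 and stops the C24 oxygen bridging to C21 in step 14.

Step 10
Reactants: 13 triethylsilyl ether of 12
Product: 14 keto acid
Conditions: RuCl3 (cat.), NaIO4, EtOAc/MeCN/H2O, rt
Reagents that add atoms: sodium periodate [Na+].[O-]I(=O)(=O)=O; water O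
Why: RuO4-catalysed oxidative cleavage of the enone, the standard degradation of 4-en-3-one steroids: C21 becomes a ketone, Cx is lost as CO2 and C15 becomes the acid.

Step 11
Reactants: 14 keto acid
Product: 15 enol lactone
Conditions: Ac2O, NaOAc, 120 °C
Reagents that add atoms: none
Why: Enol lactonisation of a δ-keto acid through the mixed anhydride; only C21 can enolise (towards C22), because C10 has no α-hydrogen, so a single lactone forms.

Step 12
Reactants: 15 enol lactone; 16 isopropenylmagnesium bromide
Product: 17 isopropenyl ketone
Conditions: THF, −78 °C (1.05 equiv of 16); aq. NH4Cl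
Reagents that add atoms: none
Why: Grignard acyl substitution on an enol lactone (first stage of the Fujimoto–Belleau reaction): C15–C17 forms while C21 leaves as its enolate and is thereby protected; the doubly neopentyl C10 ketone should not react.

Step 13
Reactants: 17 isopropenyl ketone
Product: 18 α-hydroxy ketone
Conditions: Mn(dpm)3 (cat.), PhSiH3, O2, i-PrOH/CH2Cl2, 0 °C; then P(OEt)3
Reagents that add atoms: dioxygen O=O
Why: Mukaiyama-type hydration of an enone: hydrogen-atom transfer to the CH2 terminus gives the tertiary α-keto radical at C17, which is trapped by O2 and reduced to the alcohol (O20).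

Step 14
Reactants: 18 α-hydroxy ketone
Product: 20 trans-fused oxepanone, via bicyclic hemiketal 19 (not isolated)
Conditions: Et3SiH, TMSOTf (cat.), CH2Cl2, −78 to 0 °C
Reagents that add atoms: none
Why: Reductive etherification of a hydroxy ketone: O20 closes on C21 (C10 is far more hindered) and the ring-B oxocarbenium ion takes hydride axially, from the face opposite the axial C12 methyl, which gives H21 anti to C12 and the trans A/B fusion.

Step 15
Reactants: 20 trans-fused oxepanone
Product: 21 C15 carbinol
Conditions: NaBH4, MeOH, −20 °C
Reagents that add atoms: none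
Why: Chemoselective borohydride reduction; the C15 ketone has one quaternary neighbour and the C10 ketone two, so only C15 should be reduced, which removes the competing carbonyl before step 16.

Step 16
Reactants: 21 C15 carbinol
Product: 23 C10-methylene compound, via β-silyl carbinol 22 (not isolated)
Conditions: Me3SiCH2Li (4 equiv), CeCl3, THF, −78 to 0 °C; then KH, THF, 50 °C
Reagents that add atoms: (trimethylsilyl)methyllithium C[Si](C)(C)C[Li]
Why: Peterson olefination: the small cerium-activated carbanion can attack C10 axially from the face that carries only axial hydrogens, and syn-elimination of the potassium alkoxide gives the methylene.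

Step 17
Reactants: 24 (R)-4-benzyloxazolidin-2-one; 25 acryloyl chloride
Product: 26 (R)-3-acryloyl-4-benzyloxazolidin-2-one
Conditions: MeMgBr, THF, 0 °C; then 25, −78 °C
Reagents that add atoms: none
Why: N-acylation of the magnesium salt of the oxazolidinone, which avoids polymerisation of the acrylate.

Step 18
Reactants: 27 3,3-dimethyldihydrofuran-2(3H)-one
Product: 28 3,3-dimethyltetrahydrofuran-2-ol
Conditions: DIBAL-H, CH2Cl2, −78 °C
Reagents that add atoms: none
Why: Partial reduction of a lactone to the lactol, a masked 4-hydroxy-2,2-dimethylbutanal.

Step 19
Reactants: 28 3,3-dimethyltetrahydrofuran-2-ol; 29 diethyl (2-methylallyl)phosphonate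
Product: 30 (E)-3,3,6-trimethylhepta-4,6-dien-1-ol
Conditions: n-BuLi (2.5 equiv) with 29, THF, −78 °C; then 28, DMPU, −78 °C to rt
Reagents that add atoms: none
Why: Horner–Wadsworth–Emmons-type olefination of the open lactol with an allylic phosphonate anion (α-attack, then elimination); such anions give E-dienes, and the tertiary substituent at C27 reinforces this.

Step 20
Reactants: 30 (E)-3,3,6-trimethylhepta-4,6-dien-1-ol
Product: 31 (E)-7-iodo-2,5,5-trimethylhepta-1,3-diene
Conditions: I2, PPh3, imidazole, CH2Cl2, 0 °C
Reagents that add atoms: iodine II
Why: Appel-type iodination of the primary alcohol; the diene is inert under these conditions.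

Step 21
Reactants: 31 (E)-7-iodo-2,5,5-trimethylhepta-1,3-diene; 26 (R)-3-acryloyl-4-benzyloxazolidin-2-one
Product: 32 Diels–Alder adduct
Conditions: Et2AlCl (1.4 equiv), CH2Cl2, −78 to −30 °C
Reagents that add atoms: none
Why: Auxiliary-controlled Diels–Alder reaction of the aluminium-chelated s-cis acrylimide: the 1-alkyl and 3-methyl groups of the diene both direct C6 to the α-carbon, and the endo mode sets C5/C6 cis. The diene adds to the face away from the benzyl group, which for the R auxiliary gives C5 S (the S auxiliary with isoprene is known to give the R acid).

Step 22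
Reactants: 32 Diels–Alder adduct
Product: 33 benzyl ester
Conditions: BnOH, n-BuLi, THF, −20 to 0 °C
Reagents that add atoms: benzyl alcohol OCc1ccccc1
Why: Transesterification with lithium benzyloxide, which cleaves hindered N-acyloxazolidinones at the exocyclic carbonyl and releases the auxiliary; at this temperature acyl transfer should outrun displacement of the primary iodide.

Step 23
Reactants: 33 benzyl ester
Product: 35 cis-octalone, via alkyllithium 34 (not isolated)
Conditions: t-BuLi (2.1 equiv), Et2O/pentane, −100 to −78 °C; AcOH quench at −78 °C
Reagents that add atoms: none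
Why: Iodine–lithium exchange followed by intramolecular acylation (six-membered ring) of the ester forms C31–C32 and ring D; the cold acidic quench should prevent epimerisation at C5.

Step 24
Reactants: 35 cis-octalone
Product: 36 methylene diene
Conditions: Zn, CH2Br2, TiCl4, THF/CH2Cl2, 0 °C to rt
Reagents that add atoms: dibromomethane BrCBr
Why: Takai–Lombardo methylenation, chosen because this non-basic titanium–zinc reagent methylenates enolisable ketones without epimerising the α-centre C5 (a basic ylide could turn the cis into the trans ring fusion).

Step 25
Reactants: 36 methylene diene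
Product: 37 tertiary alcohol
Conditions: Mn(dpm)3 (cat.), PhSiH3 (1.2 equiv), O2, i-PrOH/CH2Cl2, 0 °C; then P(OEt)3
Reagents that add atoms: dioxygen O=O
Why: Mukaiyama hydration: hydrogen-atom transfer is faster to the unhindered 1,1-disubstituted alkene than to the ring alkene, whose CH carbon is flanked by C6. In the favoured conformer (C7 axial on ring D) the C32 radical is trapped by O2 equatorially, away from the syn-axial C7, which puts the hydroxyl on the convex face cis to H5 and the methyl on the concave face.

Step 26
Reactants: 37 tertiary alcohol
Product: 38 diol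
Conditions: BH3·THF, 0 °C to rt; then NaOH, H2O2
Reagents that add atoms: hydrogen peroxide OO
Why: Hydroboration–oxidation of the trisubstituted alkene with boron at C7; syn addition from the convex face of the cis-fused bicycle delivers H to C2 on the H5/H6 side, which sets the C2 methyl cis to C27.

Step 27
Reactants: 38 diol
Product: 39 hydroxy ketone
Conditions: DMP, CH2Cl2, 0 °C to rt
Reagents that add atoms: none
Why: Dess–Martin oxidation of the secondary alcohol only; the near-neutral medium should not epimerise C2 or C6, and the C2 methyl is equatorial in the favoured conformer anyway.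

Step 28
Reactants: 39 hydroxy ketone
Product: 40 alkenyl boronate
Conditions: CH2(Bpin)2 (3 equiv), LiTMP, THF, 0 °C; then 39, −78 °C to rt
Reagents that add atoms: bis[(pinacolato)boryl]methane CC1(C)OB(CB2OC(C)(C)C(C)(C)O2)OC1(C)C
Why: Boron-Wittig olefination of a ketone; syn B–O elimination places the remaining boryl group away from the bulkier α-carbon (C6, next to the quaternary C27), that is cis to C2.

Step 29
Reactants: 40 alkenyl boronate
Product: 41 vinyl iodide
Conditions: NaOH (aq), THF, 0 °C; then I2
Reagents that add atoms: iodine II
Why: Iododeboronation of the alkenyl boronate through its hydroxy ate complex, which proceeds with retention and so gives iodine cis to C2.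

Step 30
Reactants: 23 C10-methylene compound; 41 vinyl iodide
Product: 43 coupled tetracycle, via alkylborane 42 (not isolated)
Conditions: 9-BBN, THF, 65 °C; then 41, Pd(dppf)Cl2 (cat.), AsPh3, Cs2CO3, DMF/H2O, 50 °C
Reagents that add atoms: none
Why: Hydroboration, then B-alkyl Suzuki–Miyaura coupling: boron adds to C9 and hydrogen to C10 from the face opposite the two axial methyls (C12, C25), which makes C9 equatorial as in the target. The coupling retains the alkene geometry of 41.

Step 31
Reactants: 43 coupled tetracycle
Product: 44 silyl-protected target
Conditions: DMP, CH2Cl2, rt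
Reagents that add atoms: none
Why: Dess–Martin oxidation of the only secondary alcohol restores the C15 ketone and merges the C15 epimers; tertiary alcohols and the alkene do not react.

Step 32
Reactants: 44 silyl-protected target
Product: 45 CNP0232921.1
Conditions: TBAF, THF, 40 °C
Reagents that add atoms: none
Why: Fluoride cleavage of the tertiary triethylsilyl ether under non-acidic conditions, which protects the exocyclic alkene and the tertiary alcohols from acid.

Compound list

1 | 2-methylcyclopentane-1,3-dione | CC1C(=O)CCC1=O | starting material
2 | methyl vinyl ketone (but-3-en-2-one) | CC(=O)C=C | starting material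
3 | 2-methyl-2-(3-oxobutyl)cyclopentane-1,3-dione | CC(=O)CCC1(C)C(=O)CCC1=O | intermediate
4 | (3aR,7aR)-3a-hydroxy-7a-methylhexahydro-1H-indene-1,5(4H)-dione (cis-fused ketol) | C[C@@]12CCC(=O)C[C@]1(O)CCC2=O | intermediate (not isolated)
5 | (R)-Hajos–Parrish ketone, (7aR)-7a-methyl-2,3,7,7a-tetrahydro-1H-indene-1,5(6H)-dione | C[C@@]12CCC(=O)C=C1CCC2=O | intermediate
6 | 1,3-dithiolane of the enone carbonyl (C15) of 5, C10 ketone free | C[C@@]12CCC3(SCCS3)C=C1CCC2=O | intermediate
7 | ethyltriphenylphosphonium bromide | CC[P+](c1ccccc1)(c1ccccc1)c1ccccc1.[Br-] | starting material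
8 | (Z)-C10-ethylidene derivative of 6 (C25 cis to C11) | C[C@@]12CCC3(SCCS3)C=C1CC/C2=C/C | intermediate
9 | (7aS,1Z)-1-ethylidene-7a-methyl-1,2,3,6,7,7a-hexahydro-5H-inden-5-one | C[C@@]12CCC(=O)C=C1CC/C2=C/C | intermediate
10 | (1S,7aR)-1-hydroxy-1-[(1R)-1-hydroxyethyl]-7a-methyl-1,2,3,6,7,7a-hexahydro-5H-inden-5-one (C10 hydroxyl anti to C12) | C[C@@]12CCC(=O)C=C1CC[C@@]2(O)[C@@H](C)O | intermediate
11 | (1S,7aR)-1-acetyl-1-hydroxy-7a-methyl-1,2,3,6,7,7a-hexahydro-5H-inden-5-one (hydroxyl anti, acetyl syn to C12) | C[C@@]12CCC(=O)C=C1CC[C@@]2(O)C(C)=O | intermediate
12 | (7S,8aR)-7-hydroxy-7,8a-dimethyl-1,2,5,6,7,8a-hexahydronaphthalene-3,8-dione (C24 hydroxyl anti, methyl syn to C12) | C[C@@]12CCC(=O)C=C1CC[C@](C)(O)C2=O | intermediate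
13 | triethylsilyl ether of 12 | C[C@@]12CCC(=O)C=C1CC[C@](C)(O[Si](CC)(CC)CC)C2=O | intermediate
14 | 3-[(1R,3S)-1,3-dimethyl-2,6-dioxo-3-(triethylsilyloxy)cyclohexyl]propanoic acid | C[C@@]1(CCC(=O)O)C(=O)CC[C@](C)(O[Si](CC)(CC)CC)C1=O | intermediate
15 | enol lactone of 14 (lactone carbonyl C15, enol ether O–C21=C22, C10 ketone, C24 silyl ether) | C[C@@]12CCC(=O)OC1=CC[C@](C)(O[Si](CC)(CC)CC)C2=O | intermediate
16 | isopropenylmagnesium bromide | CC(=C)[Mg]Br | starting material
17 | (2R,4S)-2,4-dimethyl-2-(4-methyl-3-oxopent-4-en-1-yl)-4-(triethylsilyloxy)cyclohexane-1,3-dione | C[C@@]1(CCC(=O)C(C)=C)C(=O)CC[C@](C)(O[Si](CC)(CC)CC)C1=O | intermediate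
18 | (2R,4S)-2-(4-hydroxy-4-methyl-3-oxopentyl)-2,4-dimethyl-4-(triethylsilyloxy)cyclohexane-1,3-dione | C[C@@]1(CCC(=O)C(C)(C)O)C(=O)CC[C@](C)(O[Si](CC)(CC)CC)C1=O | intermediate
19 | bicyclic hemiketal of 18 (O20 bonded to C21, hydroxyl on C21) | O=C1[C@]2(C)CCC(=O)C(C)(C)OC2(O)CC[C@]1(C)O[Si](CC)(CC)CC | intermediate (not isolated)
20 | trans-fused perhydro-1-benzoxepine-3,6-dione (C15 and C10 ketones, H21 anti to C12, C24 silyl ether) | O=C1[C@]2(C)CCC(=O)C(C)(C)O[C@H]2CC[C@]1(C)O[Si](CC)(CC)CC | intermediate
21 | C15 carbinol of 20 (C15 epimers), C10 ketone retained | O=C1[C@]2(C)CCC(O)C(C)(C)O[C@H]2CC[C@]1(C)O[Si](CC)(CC)CC | intermediate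
22 | C10 adduct of 21 bearing hydroxyl and trimethylsilylmethyl on C10 | C[Si](C)(C)CC1(O)[C@]2(C)CCC(O)C(C)(C)O[C@H]2CC[C@]1(C)O[Si](CC)(CC)CC | intermediate (not isolated)
23 | C10-methylene compound (C10=C9H2, C15 carbinol, C24 silyl ether) | C=C1[C@]2(C)CCC(O)C(C)(C)O[C@H]2CC[C@]1(C)O[Si](CC)(CC)CC | intermediate
24 | (R)-4-benzyloxazolidin-2-one | O=C1N[C@H](Cc2ccccc2)CO1 | starting material
25 | acryloyl chloride | C=CC(=O)Cl | starting material
26 | (R)-3-acryloyl-4-benzyloxazolidin-2-one | C=CC(=O)N1[C@H](Cc2ccccc2)COC1=O | intermediate
27 | 3,3-dimethyldihydrofuran-2(3H)-one | CC1(C)CCOC1=O | starting material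
28 | 3,3-dimethyltetrahydrofuran-2-ol (lactol, anomers) | CC1(C)CCOC1O | intermediate
29 | diethyl (2-methylallyl)phosphonate | CCOP(=O)(CC(C)=C)OCC | starting material
30 | (E)-3,3,6-trimethylhepta-4,6-dien-1-ol | OCCC(C)(C)/C=C/C(C)=C | intermediate
31 | (E)-7-iodo-2,5,5-trimethylhepta-1,3-diene | ICCC(C)(C)/C=C/C(C)=C | intermediate
32 | (R)-4-benzyl-3-{[(1S,2R)-2-(4-iodo-2-methylbutan-2-yl)-4-methylcyclohex-3-en-1-yl]carbonyl}oxazolidin-2-one (cis) | CC1=C[C@H]([C@H](CC1)C(=O)N1[C@H](Cc2ccccc2)COC1=O)C(C)(C)CCI | intermediate
33 | benzyl (1S,2R)-2-(4-iodo-2-methylbutan-2-yl)-4-methylcyclohex-3-ene-1-carboxylate | CC1=C[C@H]([C@H](CC1)C(=O)OCc1ccccc1)C(C)(C)CCI | intermediate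
34 | primary alkyllithium from 33 (C31–Li) | CC1=C[C@H]([C@H](CC1)C(=O)OCc1ccccc1)C(C)(C)CC[Li] | intermediate (not isolated)
35 | (4aR,8aS)-4,4,6-trimethyl-3,4,4a,7,8,8a-hexahydronaphthalen-1(2H)-one (cis-fused) | CC1=C[C@@H]2[C@H](CC1)C(=O)CCC2(C)C | intermediate
36 | (4aR,8aS)-4,4,6-trimethyl-1-methylene-1,2,3,4,4a,7,8,8a-octahydronaphthalene | CC1=C[C@@H]2[C@H](CC1)C(=C)CCC2(C)C | intermediate
37 | (1S,4aR,8aS)-1,4,4,6-tetramethyl-1,2,3,4,4a,7,8,8a-octahydronaphthalen-1-ol (hydroxyl cis to H5) | CC1=C[C@@H]2[C@H](CC1)[C@@](C)(O)CCC2(C)C | intermediate
38 | (1S,4aR,5S,6R,8aS)-1,4,4,6-tetramethyldecahydronaphthalene-1,5-diol | C[C@@H]1CC[C@H]2[C@@H]([C@H]1O)C(C)(C)CC[C@]2(C)O | intermediate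
39 | (2R,4aS,5S,8aR)-5-hydroxy-2,5,8,8-tetramethyloctahydronaphthalen-1(2H)-one | C[C@@H]1CC[C@H]2[C@@H](C1=O)C(C)(C)CC[C@]2(C)O | intermediate
40 | (E)-alkenyl pinacol boronate from 39 (C7=C8H–B, boron cis to C2) | C[C@@H]1CC[C@H]2[C@@H](/C1=C/B3OC(C)(C)C(C)(C)O3)C(C)(C)CC[C@]2(C)O | intermediate
41 | (1S,4aR,6R,8aS,E)-5-(iodomethylidene)-1,4,4,6-tetramethyldecahydronaphthalen-1-ol (iodine cis to C2) | C[C@@H]1CC[C@H]2[C@@H](/C1=C/I)C(C)(C)CC[C@]2(C)O | intermediate
42 | B-alkyl-9-BBN from 23 (boron on C9, H10 anti to C12, C15 oxygen as its 9-BBN borinate) | C(B1C2CCCC1CCC2)[C@H]1[C@]2(C)CCC(OB3C4CCCC3CCC4)C(C)(C)O[C@H]2CC[C@]1(C)O[Si](CC)(CC)CC | intermediate (not isolated)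
43 | coupled tetracycle (C15 carbinol, C24 silyl ether, C32 free hydroxyl) | C[C@@H]1CC[C@H]2[C@@H](/C1=C/C[C@H]1[C@]3(C)CCC(O)C(C)(C)O[C@H]3CC[C@]1(C)O[Si](CC)(CC)CC)C(C)(C)CC[C@]2(C)O | intermediate
44 | C24 triethylsilyl ether of the target | C[C@@H]1CC[C@H]2[C@@H](/C1=C/C[C@H]1[C@]3(C)CCC(=O)C(C)(C)O[C@H]3CC[C@]1(C)O[Si](CC)(CC)CC)C(C)(C)CC[C@]2(C)O | intermediate
45 | CNP0232921.1 | C[C@@H]1CC[C@H]2[C@@H](/C1=C/C[C@H]1[C@]3(C)CCC(=O)C(C)(C)O[C@H]3CC[C@]1(C)O)C(C)(C)CC[C@]2(C)O | target

Total step count: 32. Longest linear sequence: 19 steps (steps 1 to 16, then 30 to 32); the left half takes 13 steps (17 to 29).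

Least certain steps

Step 8 (key step). The 1,2-shift may be misdirected: the quaternary C11 may migrate instead of C23, a second ketol shift may follow, or the reaction may pass through the anti conformer and give the C24 epimer, because the Lewis acid does not enforce a single reactive geometry. The fallback sets out from 6. A Lewis-acid-mediated one-carbon ring expansion with trimethylsilyldiazomethane (BF3·OEt2, then desilylation), in which the CH2 carbon migrates, would give cyclohexanone F1. Methylation of its only enolisable position (LDA, MeI) would give methyl ketone F2. Enolate oxygenation (KOtBu, O2, P(OEt)3) on the face opposite the syn-axial C12 methyl would give hydroxy ketone F3, and hydrolysis of the dithiolane as in step 5 returns to the route at 12.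

Step 28. Facial discrimination in the olefination may be poor because both α-carbons of the C7 ketone are tertiary, and the basic carbanion may enolise the ketone and scramble C2 or C6. The fallback sets out from 39. Wittig methoxymethylenation (Ph3P=CHOMe) would give enol ether F4 and mild acid hydrolysis aldehyde F5. O-triflation of its equilibrated potassium enolate (KHMDS, PhNTf2), with oxygen on the less hindered C2 side, would give enol triflate F6, which takes the place of 41 in step 30 and returns to the route at 43.

Step 30. Hydroboration by the bulky 9-BBN may stall at an alkene flanked by two fully substituted carbons, and slow transmetalation of the hindered alkylborane may let protodeboronation or reduction of the iodide compete. The fallback sets out from 23. BH3·THF then NaOH/H2O2 would give primary alcohol F7, and I2/PPh3/imidazole would convert only the primary hydroxyl to iodide F8. Iodine–lithium exchange (t-BuLi), capture with B-methoxy-9-BBN and coupling of the resulting borinate with 41 under the same palladium conditions returns to the route at 43.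

Step 25. Hydrogen-atom transfer may also reach the ring alkene (over-hydration), or oxygen may be captured on the concave face and give the C32 epimer. The fallback sets out from 35. BH3·THF then NaOH/H2O2 would give diol F9 and Dess–Martin oxidation diketone F10. Zn/CH2Br2/TiCl4 methylenation of the less hindered C32 carbonyl would give methylene ketone F11. Epoxidation with dimethyldioxirane from the convex face would give spiro-epoxide F12, LiAlH4 would open it at CH2 and reduce C7 to diol F13, and Dess–Martin oxidation returns to the route at 39.

Step 16. Addition to the doubly neopentyl C10 carbonyl may fail, or the C10 alkoxide may take the silyl group from O24 and block the elimination. The fallback sets out from 21. Addition of the smallest carbon nucleophile (MeLi, CeCl3) would give tertiary carbinol F14, and dehydration with Martin sulfurane, which can only remove a hydrogen of the new methyl because C11 and C24 bear none, returns to the route at 23.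

Step 12. A second addition of the Grignard reagent to the liberated isopropenyl ketone may compete once the tetrahedral intermediate collapses. The fallback sets out from 14. Oxalyl chloride would give acid chloride F15, and palladium-catalysed Stille acylation with tributyl(isopropenyl)stannane, which tolerates the two ketones, returns to the route at 17.

## Further compounds

F1 | step 8 | ring-expanded cyclohexanone, dithiolane retained (C10 ketone, C24 as CH2) | C[C@@]12CCC3(SCCS3)C=C1CCCC2=O
F2 | step 8 | C24-methyl ketone (C24 epimers) | C[C@@]12CCC3(SCCS3)C=C1CCC(C)C2=O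
F3 | step 8 | dithiolane of 12 | C[C@@]12CCC3(SCCS3)C=C1CC[C@](C)(O)C2=O
F4 | step 28 | methyl enol ether at C7=C8 (geometry not fixed) | C[C@@H]1CC[C@H]2[C@@H](C1=COC)C(C)(C)CC[C@]2(C)O
F5 | step 28 | C7 carbaldehyde (C7 epimers) | C[C@@H]1CC[C@H]2[C@@H](C1C=O)C(C)(C)CC[C@]2(C)O
F6 | step 28 | (E)-enol triflate (triflate oxygen cis to C2) | C[C@@H]1CC[C@H]2[C@@H](/C1=C/OS(=O)(=O)C(F)(F)F)C(C)(C)CC[C@]2(C)O
F7 | step 30 | C9 primary alcohol of the right half (H10 anti to C12) | OC[C@H]1[C@]2(C)CCC(O)C(C)(C)O[C@H]2CC[C@]1(C)O[Si](CC)(CC)CC
F8 | step 30 | C9 primary iodide | IC[C@H]1[C@]2(C)CCC(O)C(C)(C)O[C@H]2CC[C@]1(C)O[Si](CC)(CC)CC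
F9 | step 25 | decalin diol with C7 and C32 secondary carbinols (C32 epimers) | C[C@@H]1CC[C@H]2[C@@H]([C@H]1O)C(C)(C)CCC2O
F10 | step 25 | cis-decalin-C7,C32-dione | C[C@@H]1CC[C@H]2[C@@H](C1=O)C(C)(C)CCC2=O
F11 | step 25 | C32-methylene C7-ketone | C[C@@H]1CC[C@H]2[C@@H](C1=O)C(C)(C)CCC2=C
F12 | step 25 | C32 spiro-epoxide (oxygen on the convex face) | C[C@@H]1CC[C@H]2[C@@H](C1=O)C(C)(C)CC[C@@]23CO3
F13 | step 25 | C7,C32-diol (C7 epimers) | C[C@@H]1CC[C@H]2[C@@H](C1O)C(C)(C)CC[C@]2(C)O
F14 | step 16 | C10 methyl carbinol (C10 and C15 epimers) | CC1(O)[C@]2(C)CCC(O)C(C)(C)O[C@H]2CC[C@]1(C)O[Si](CC)(CC)CC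
F15 | step 12 | acid chloride of 14 | C[C@@]1(CCC(=O)Cl)C(=O)CC[C@](C)(O[Si](CC)(CC)CC)C1=O
A1 | alternative 1 | tricyclic furanone photoadduct | CC(C)(C)[Si](C)(C)OC[C@H]1[C@]3(C)C[C@H]4C(=O)C(C)(C)O[C@@]34CC[C@]1(C)O[Si](C)(C)C
A2 | alternative 2 | bicyclic oxepane hydroxy β-keto ester | COC(=O)[C@H]1[C@]2(C)CC[C@H](O)C(C)(C)O[C@H]2CCC1=O
A3 | alternative 3 | cis-disubstituted cyclohexenecarboxylic acid | CC1=C[C@@H](C(C)(C)CCO[Si](C)(C)C(C)(C)C)[C@@H](C(=O)O)CC1
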